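Ring A is disconnected across C6–C1 and C4–C5. Its ether carbon C6, flanked by the pentyl carbon C1 and the hydroxyl carbon C5, is the central carbon of a malonate, and the C3/C5 oxygens are the carbonyls of a cyclohexane-1,3-dione. The hindered diaryl ether oxygen is therefore installed early by a simple phenol O-alkylation. In step 6 the aryloxymalonate 8 and enone 9 undergo a Michael–Claisen annulation that builds ring A around the oxygen-bearing carbon in one operation. Precursor 8 carries ring B with its acid as a tert-butyl ester, inert to the malonate anion, and its pentanoyl group as a pentynyl group. Late aromatisation and alkyne-to-ketone unmasking finish the target.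

Key step: step 6

Remark: the target has no stereocentre; its 2-acylbenzoic acid unit can equilibrate with the cyclic lactol tautomer, and the open keto acid is taken as the structure to be made.

Step 1
Reactants: 1 2-bromo-4,6-dimethoxybenzaldehyde
Product: 2 2-bromo-6-hydroxy-4-methoxybenzaldehyde
Conditions: BCl3 (1.5 equiv), CH2Cl2, −10 °C to rt; H2O
Reagents that add atoms: none
Why: BCl3 chelates the aldehyde oxygen and the ortho methoxy oxygen, so chloride cleaves only that O–methyl bond (chelation-controlled Lewis acid demethylation) and the para methoxy group survives.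

Step 2
Reactants: 2 2-bromo-6-hydroxy-4-methoxybenzaldehyde
Product: 3 2-bromo-6-hydroxy-4-methoxybenzoic acid
Conditions: NaClO2, NaH2PO4, 2-methylbut-2-ene, t-BuOH/THF/H2O, 0 °C to rt
Reagents that add atoms: sodium chlorite, [Na+].[O-]Cl=O
Why: Pinnick oxidation, in which 2-methylbut-2-ene traps the hypochlorous acid so that the activated phenol ring is not chlorinated, and which is run before the alkyne is introduced so that no alkynyl acid has to be handled here.

Step 3
Reactants: 3 2-bromo-6-hydroxy-4-methoxybenzoic acid
Product: 4 tert-butyl 2-bromo-6-hydroxy-4-methoxybenzoate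
Conditions: tert-butyl 2,2,2-trichloroacetimidate (2.5 equiv), CH2Cl2/cyclohexane, rt
Reagents that add atoms: tert-butyl 2,2,2-trichloroacetimidate, CC(C)(C)OC(=N)C(Cl)(Cl)Cl
Why: the acid protonates the imidate and its carboxylate captures the tert-butyl cation (esterification by alkyl–oxygen bond formation), so the flanked carbonyl carbon need not be attacked and the hydrogen-bonded phenol, which needs a Lewis acid to react, stays free.

Step 4
Reactants: 4 tert-butyl 2-bromo-6-hydroxy-4-methoxybenzoate; 5 pent-1-yne
Product: 6 tert-butyl 2-hydroxy-4-methoxy-6-(pent-1-yn-1-yl)benzoate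
Conditions: Pd(PPh3)2Cl2 (5 mol %), CuI (10 mol %), Et3N, DMF, 70 °C, sealed tube
Reagents that add atoms: none
Why: Sonogashira coupling at a bromide that is activated by the ortho ester and has both oxygen donors meta; the phenol is meta to the new alkyne and cannot add to it.

Step 5
Reactants: 6 tert-butyl 2-hydroxy-4-methoxy-6-(pent-1-yn-1-yl)benzoate; 7 dimethyl 2-chloropropanedioate (dimethyl chloromalonate)
Product: 8 dimethyl 2-[2-(tert-butoxycarbonyl)-5-methoxy-3-(pent-1-yn-1-yl)phenoxy]propanedioate
Conditions: K2CO3, DMF, 40 °C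
Reagents that add atoms: none
Why: Williamson-type SN2 displacement of chloride from the doubly activated malonate carbon by the phenoxide; the chloride avoids halogen transfer to the electron-rich ring, and the hindered tert-butyl ester resists attack by the malonate carbanion, which a methyl ester here would invite with loss of one ester group to an aromatic 3-hydroxybenzofuran.

Step 6
Reactants: 8 dimethyl 2-[2-(tert-butoxycarbonyl)-5-methoxy-3-(pent-1-yn-1-yl)phenoxy]propanedioate; 9 (E)-non-3-en-2-one
Product: 11 methyl 1-[2-(tert-butoxycarbonyl)-5-methoxy-3-(pent-1-yn-1-yl)phenoxy]-2,4-dioxo-6-pentylcyclohexane-1-carboxylate (racemic mixture of diastereomers), via Michael adduct 10 (not isolated)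
Conditions: NaOMe (1.2 equiv), MeOH, 9 added slowly, 65 °C, Ar; then 1 M HCl, 0 °C
Reagents that add atoms: none
Why: Methoxide deprotonates the aryloxymalonate carbon (ring A C6), which adds in Michael fashion to the β-carbon of 9 (C1) to give 10; the methyl ketone enolate of 10 (C4) then attacks one of the two methyl esters (C5) in a Claisen condensation, and the new 1,3-dione is deprotonated at once, which makes the sequence irreversible. The closest known reaction is the Michael–Claisen annulation of dimethyl malonate with this same enone, the cyclohexanedione route to 5-pentylresorcinol. Ring A closes in a 6-exo-trig mode, the enolate carbon attacking an ester carbonyl that lies outside the forming ring. In the numbering of 11, C6 is set in the conjugate addition with no controlling element and C1 by which of the two diastereotopic esters is attacked, so a diastereomer mixture is expected and accepted because both centres later become aromatic carbons. The step needs addition and ring closure to outrun attack of the carbanion on ring B: the tert-butyl ester between two ortho substituents is a poor acyl acceptor, a five-membered acylation product could not be held as an enolate, and the pentynyl group, unlike a pentanoyl group, has no enolate that could close onto the ester.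

Step 7
Reactants: 11 methyl 1-[2-(tert-butoxycarbonyl)-5-methoxy-3-(pent-1-yn-1-yl)phenoxy]-2,4-dioxo-6-pentylcyclohexane-1-carboxylate
Product: 14 2-[(2,4-dioxo-6-pentylcyclohexyl)oxy]-4-methoxy-6-(pent-1-yn-1-yl)benzoic acid (mixture of diastereomers), via β-keto acid 12 (not isolated), via tert-butyl ester dione 13 (not isolated)
Conditions: 2 M NaOH, MeOH, 65 °C; 1 M HCl to pH 2, extraction; crude in TFA/CH2Cl2 (1:4), rt
Reagents that add atoms: none
Why: saponification of the methyl ester (the tert-butyl ester and the dione enolate are inert to hydroxide), decarboxylation of β-keto acid 12 on acidification and acidolysis of the tert-butyl ester in TFA are each standard, and the acid meets the alkyne only at room temperature with no π-acid present.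

Step 8
Reactants: 14 2-[(2,4-dioxo-6-pentylcyclohexyl)oxy]-4-methoxy-6-(pent-1-yn-1-yl)benzoic acid
Product: 17 2-(2,4-dihydroxy-6-pentylphenoxy)-4-methoxy-6-(pent-1-yn-1-yl)benzoic acid, via tris(trimethylsilyl) dienol ether 15 (not isolated), via tris(trimethylsilyl) arene 16 (not isolated)
Conditions: TMSOTf (3.6 equiv), Et3N, CH2Cl2, 0 °C; volatiles removed, pentane, filtration; DDQ (1.05 equiv), 2,6-lutidine, CH2Cl2, −20 to 0 °C; 1 M HCl, THF, rt
Reagents that add atoms: none
Why: soft enolisation turns the dione into a bis(silyloxy)cyclohexa-1,3-diene from which DDQ abstracts hydride in the cold (cyclohexadiene-to-arene dehydrogenation), and the phenols emerge silylated and so shielded from over-oxidation until the acidic work-up frees them.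

Step 9
Reactants: 17 2-(2,4-dihydroxy-6-pentylphenoxy)-4-methoxy-6-(pent-1-yn-1-yl)benzoic acid
Product: 19 2-(2,4-dihydroxy-6-pentylphenoxy)-4-methoxy-6-pentanoylbenzoic acid (CNP0189595.0), via (Z)-butylidenephthalide 18 (not isolated)
Conditions: AgI (20 mol %), DMF, 60 °C, dark, Ar; then THF, degassed 1 M NaOH, rt; 1 M HCl, 0 °C
Reagents that add atoms: sodium hydroxide, [Na+].[OH-]
Why: silver-catalysed anti addition of the carboxylate to the alkyne in the 5-exo-dig mode should give the (Z)-enol lactone 18, whose acyl–oxygen bond hydroxide cleaves to the aryl ketone enolate and the carboxylate, and acidification then gives the keto acid, with oxygen excluded to protect the resorcinolate.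

Compound list
1 | 2-bromo-4,6-dimethoxybenzaldehyde | COc1cc(Br)c(C=O)c(OC)c1 | starting material
2 | 2-bromo-6-hydroxy-4-methoxybenzaldehyde | COc1cc(O)c(C=O)c(Br)c1 | intermediate
3 | 2-bromo-6-hydroxy-4-methoxybenzoic acid | COc1cc(O)c(C(=O)O)c(Br)c1 | intermediate
4 | tert-butyl 2-bromo-6-hydroxy-4-methoxybenzoate | COc1cc(O)c(C(=O)OC(C)(C)C)c(Br)c1 | intermediate
5 | pent-1-yne | CCCC#C | starting material
6 | tert-butyl 2-hydroxy-4-methoxy-6-(pent-1-yn-1-yl)benzoate | CCCC#Cc1cc(OC)cc(O)c1C(=O)OC(C)(C)C | intermediate
7 | dimethyl 2-chloropropanedioate | COC(=O)C(Cl)C(=O)OC | starting material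
8 | dimethyl 2-[2-(tert-butoxycarbonyl)-5-methoxy-3-(pent-1-yn-1-yl)phenoxy]propanedioate | COC(=O)C(Oc1cc(OC)cc(C#CCCC)c1C(=O)OC(C)(C)C)C(=O)OC | intermediate
9 | (E)-non-3-en-2-one | CCCCC/C=C/C(C)=O | starting material
10 | dimethyl 2-[2-(tert-butoxycarbonyl)-5-methoxy-3-(pent-1-yn-1-yl)phenoxy]-2-(2-oxononan-4-yl)propanedioate (racemic; not isolated) | CCCCCC(CC(C)=O)C(Oc1cc(OC)cc(C#CCCC)c1C(=O)OC(C)(C)C)(C(=O)OC)C(=O)OC | intermediate
11 | methyl 1-[2-(tert-butoxycarbonyl)-5-methoxy-3-(pent-1-yn-1-yl)phenoxy]-2,4-dioxo-6-pentylcyclohexane-1-carboxylate (racemic, mixture of C1/C6 diastereomers; drawn as the diketone) | COC(=O)C1(Oc2cc(OC)cc(C#CCCC)c2C(=O)OC(C)(C)C)C(CCCCC)CC(=O)CC1=O | intermediate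
12 | 1-[2-(tert-butoxycarbonyl)-5-methoxy-3-(pent-1-yn-1-yl)phenoxy]-2,4-dioxo-6-pentylcyclohexane-1-carboxylic acid (diastereomer mixture; not isolated) | OC(=O)C1(Oc2cc(OC)cc(C#CCCC)c2C(=O)OC(C)(C)C)C(CCCCC)CC(=O)CC1=O | intermediate
13 | tert-butyl 2-[(2,4-dioxo-6-pentylcyclohexyl)oxy]-4-methoxy-6-(pent-1-yn-1-yl)benzoate (diastereomer mixture; not isolated) | CCCCCC1CC(=O)CC(=O)C1Oc1cc(OC)cc(C#CCCC)c1C(=O)OC(C)(C)C | intermediate
14 | 2-[(2,4-dioxo-6-pentylcyclohexyl)oxy]-4-methoxy-6-(pent-1-yn-1-yl)benzoic acid (diastereomer mixture) | CCCCCC1CC(=O)CC(=O)C1Oc1cc(OC)cc(C#CCCC)c1C(=O)O | intermediate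
15 | trimethylsilyl 2-{[2,4-bis(trimethylsilyloxy)-6-pentylcyclohexa-1,3-dien-1-yl]oxy}-4-methoxy-6-(pent-1-yn-1-yl)benzoate (racemic; one of two convergent dienol ether regioisomers drawn; not isolated) | CCCCCC1CC(O[Si](C)(C)C)=CC(O[Si](C)(C)C)=C1Oc1cc(OC)cc(C#CCCC)c1C(=O)O[Si](C)(C)C | intermediate
16 | trimethylsilyl 2-[2,4-bis(trimethylsilyloxy)-6-pentylphenoxy]-4-methoxy-6-(pent-1-yn-1-yl)benzoate (not isolated) | CCCCCc1cc(O[Si](C)(C)C)cc(O[Si](C)(C)C)c1Oc1cc(OC)cc(C#CCCC)c1C(=O)O[Si](C)(C)C | intermediate
17 | 2-(2,4-dihydroxy-6-pentylphenoxy)-4-methoxy-6-(pent-1-yn-1-yl)benzoic acid | CCCCCc1cc(O)cc(O)c1Oc1cc(OC)cc(C#CCCC)c1C(=O)O | intermediate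
18 | (3Z)-3-butylidene-7-(2,4-dihydroxy-6-pentylphenoxy)-5-methoxy-2-benzofuran-1(3H)-one (not isolated) | CCC/C=C1\OC(=O)c2c(Oc3c(O)cc(O)cc3CCCCC)cc(OC)cc12 | intermediate
19 | 2-(2,4-dihydroxy-6-pentylphenoxy)-4-methoxy-6-pentanoylbenzoic acid | CCCCCc1cc(O)cc(O)c1Oc1cc(OC)cc(C(=O)CCCC)c1C(=O)O | target

Total step count: 9. Longest linear sequence: 9 steps (1 to 19); 5, 7 and 9 are purchased.

Steps most likely to fail

Step 6. Conjugate addition of the crowded, fully substituted malonate carbanion to the β-pentyl enone may be slow and reversible, so that base-induced self-condensation of 9 and slow methoxide cleavage of 8 use up the partners before the ring closes. The fallback sets out from 8 and replaces 9 by the purchased ynone non-3-yn-2-one F1 under the same NaOMe/MeOH conditions. Its sp-hybridised β-carbon is more electrophilic and much less hindered. The vinylogous adduct can equilibrate between its alkene isomers under methoxide, so the Z isomer can close to methyl 1-[2-(tert-butoxycarbonyl)-5-methoxy-3-(pent-1-yn-1-yl)phenoxy]-2,4-dioxo-6-pentylcyclohex-5-ene-1-carboxylate F2, which is already at the oxidation level of the resorcinol. TFA in CH2Cl2 would cleave the tert-butyl ester to 2-{[1-(methoxycarbonyl)-2,4-dioxo-6-pentylcyclohex-5-en-1-yl]oxy}-4-methoxy-6-(pent-1-yn-1-yl)benzoic acid F3. Aqueous NaOH followed by HCl would then remove the C1 ester with loss of CO2 and spontaneous tautomerisation to the arene. The fallback comes back to the route at 17 and makes step 8 unnecessary.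

Step 8. Silylation may stop at the mono-silyl vinylogous ester, which DDQ does not touch in the cold, or the very electron-rich arene may be oxidised further once it forms. The fallback moves the dehydrogenation to the end, where no alkyne is left and an iodine-catalysed method becomes usable. From 14, AgI in DMF would give (3Z)-3-butylidene-7-[(2,4-dioxo-6-pentylcyclohexyl)oxy]-5-methoxy-2-benzofuran-1(3H)-one F4. Aqueous NaOH then HCl would open it to 2-[(2,4-dioxo-6-pentylcyclohexyl)oxy]-4-methoxy-6-pentanoylbenzoic acid F5. I2 (20 mol %) in DMSO at 80 °C would aromatise the dione by α-iodination, loss of HI and reoxidation of iodide by DMSO, arriving directly at 19.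

Step 7. Hydroxide attack on the ester at the fully substituted, neopentyl-like C1 may be slow, and long heating in alkali invites cleavage of the β-dicarbonyl ring. The fallback removes the ester by dealkylation instead of acyl substitution. From 11, LiCl in wet DMSO at 130 °C (Krapcho reaction: chloride attacks the O-methyl carbon and the carboxylate loses CO2) should give 13, which re-enters the route at the TFA stage of step 7. This fallback makes no new compound (F0).

Further compounds
F1 | step 6 | non-3-yn-2-one | CCCCCC#CC(C)=O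
F2 | step 6 | methyl 1-[2-(tert-butoxycarbonyl)-5-methoxy-3-(pent-1-yn-1-yl)phenoxy]-2,4-dioxo-6-pentylcyclohex-5-ene-1-carboxylate (racemic) | COC(=O)C1(Oc2cc(OC)cc(C#CCCC)c2C(=O)OC(C)(C)C)C(CCCCC)=CC(=O)CC1=O
F3 | step 6 | 2-{[1-(methoxycarbonyl)-2,4-dioxo-6-pentylcyclohex-5-en-1-yl]oxy}-4-methoxy-6-(pent-1-yn-1-yl)benzoic acid (racemic) | COC(=O)C1(Oc2cc(OC)cc(C#CCCC)c2C(=O)O)C(CCCCC)=CC(=O)CC1=O
F4 | step 8 | (3Z)-3-butylidene-7-[(2,4-dioxo-6-pentylcyclohexyl)oxy]-5-methoxy-2-benzofuran-1(3H)-one (diastereomer mixture) | CCC/C=C1\OC(=O)c2c(OC3C(CCCCC)CC(=O)CC3=O)cc(OC)cc12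
F5 | step 8 | 2-[(2,4-dioxo-6-pentylcyclohexyl)oxy]-4-methoxy-6-pentanoylbenzoic acid (diastereomer mixture) | CCCCCC1CC(=O)CC(=O)C1Oc1cc(OC)cc(C(=O)CCCC)c1C(=O)O
F0 | step 7 | none | none
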